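## Structural features

The target is an 18-membered macrocyclic bis(bibenzyl) in which four benzene rings are joined in the order A–O–B–CH(OH)–CH2–C–O–D–CH2CH2–A; ring A is the catechol ring, ring B a para-phenylene, ring C a 1,2,3-trisubstituted ring and ring D a meta-phenylene. Ring A carries on three neighbouring carbons a hydroxyl, a second hydroxyl that lies para to the ethylene bridge, and the ether oxygen to ring B; ring C carries in the same way the benzylic CH2, the ether oxygen to ring D and a free hydroxyl. The only stereocentre is the benzylic carbinol carbon on ring B, which is (S) (OH > ring B carbon > CH2 > H); it has no stereogenic neighbour, so a reagent has to set it. The fragile parts are the electron-rich catechol, which oxidises easily once deprotonated, and the secondary benzylic alcohol para to an aryloxy group, which ionises in acid and can be lost by elimination or hydrogenolysis. The real difficulty is to close a cyclophane-type 18-membered ring through a diaryl ether bond to an electron-rich ring that has no activating group, and to place three oxygens in a row on ring A without regiochemical ambiguity. The key step uses the ring A hydroxyl para to the bridge: flanked by two bromines, this phenol is the most easily oxidised site, the ring B phenol oxygen attacks one of its two equivalent ortho carbons, and the bromine left on the other ortho carbon becomes the second catechol oxygen.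

## Logic of the disconnections

22 from 21: the two O–CH2Ph bonds are cut. The catechol and the ring C phenol are thereby exposed only in the last, neutral step, with no base near the free catechol. The forward step must cleave two benzyl aryl ethers without touching the benzylic C–OH bond.

21 from 20: the carbinol C–H bond is cut, which leads back to the ketone. The ketone is needed anyway at the ring-closing stage, and the stereocentre can then be set by a chiral catalyst. The demand is face selectivity on a ketone held inside a macrocycle.

20 from 18 (through 19): the ring A carbon–oxygen bond of the outer catechol hydroxyl is traced to a carbon–boron and then a carbon–bromine bond. The bromine is already in place from the ring closure, so no regiochemical question arises. The forward step must use bases too weak to enolise the benzyl aryl ketone.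

18 from 17: the O–benzyl bond on ring A is cut. The group protects the hindered phenol during borylation and leaves in the final step together with the ring C benzyl group. The forward step must alkylate oxygen and not the ketone alpha-carbon.

17 from 15 (through 16): the ring A carbon–oxygen bond to ring B is cut, which opens the macrocycle. The result is an open chain with a symmetrical 3,5-dibromo-4-hydroxyphenyl ring A and a 4-hydroxyphenyl ketone as ring B. The forward step must oxidise ring A alone, must form the carbon–oxygen bond at an ortho carbon, and must run at high dilution.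

15 from 9 and 12 (through 13 and 14): the bond between the carbonyl carbon and the CH2 group is cut, giving two fragments of similar size. The ring C aldehyde is used directly without reduction or halogenation, and the acid needed to unveil the ketone also frees the ring B phenol. The forward olefination must tolerate the acidic dibromophenol as its phenoxide.

12 from 10 (through 11): the carbon–nitrogen and carbon–phosphorus bonds are cut. This turns a commercial aldehyde into an acyl anion equivalent in one operation. The demand is only clean three-component condensation.

9 from 8 and 8 from 7: the two carbon–bromine bonds and then the O–tert-butyl bond are cut. Bromination is placed here because the ring A phenol is then the only strongly activated ring: ring C is deactivated by its formyl group and ring B is not yet present. The forward steps must leave the aldehyde and the benzyl ether intact.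

7 from 4 and 6: the ring C carbon–oxygen bond of the second diaryl ether is cut. Fluoride ortho to a formyl group makes this a nucleophilic aromatic substitution, and 4 has only one free phenol. The demand is displacement at a carbon flanked by two substituents.

6 from 5: the O–benzyl bond on ring C is cut; the forward step is a simple etherification that masks the hydroxyl next to fluorine.

4 from 1 and 2 (through 3): the bond between ring D and the benzylic CH2 is cut. Hydroboration and alkyl–aryl coupling give the bibenzyl directly, with no olefin to hydrogenate. The forward coupling must tolerate a free phenol.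

## Other disconnections considered

Alternative 1: The cut is the bond between the ring C oxygen and the ring D carbon, made in two stages. The fully protected 18-membered ether A2 is traced to the 19-membered macrolactone A1, in which a ring D carboxyl group is esterified by the ring C phenol. In the forward direction A1 would be heated with Ni(cod)2, 3,4-bis(dicyclohexylphosphino)thiophene and K3PO4. Zerovalent nickel would insert into the acyl–oxygen bond, carbon monoxide would be lost, and reductive elimination would give the diaryl ether with contraction of the ring by one atom.
- In its favour: macrolactonisation is among the most dependable ways to close a large ring, so ring formation is separated from the difficult carbon–oxygen bond formation. The carbinol would be set on an open-chain ketone and carried as a silyl ether, which avoids an asymmetric reduction inside a cyclophane. On both points this plan is better than the chosen one.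
- Against it here: decarbonylative etherification is established mainly for aryl esters of azine carboxylic acids. A1 is a plain benzoate of a phenol flanked by CH2 and OBn, so both insertion and reductive elimination should be slow. The high temperature needed puts the benzylic silyl ether at risk, and the benzyl aryl ethers are themselves possible substrates for zerovalent nickel. A ring-contracting version has no close analogue.
- Comparison: this plan leaves the ring A–O–ring B ether and the three adjacent oxygens of ring A to be solved by other chemistry, whereas the chosen key step solves both at once. The chosen ring closure follows a known reaction type, and the nickel step would be new on this substrate class. In step count the two are expected to be similar up to ring closure. A1 then needs decarbonylation, desilylation and hydrogenolysis, so no saving is expected. The two plans are equal in ending with a hydrogenolysis.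

Alternative 2: The cut is the bond between the carbinol carbon and the CH2 group. The tris-silyl ether A4 of the target is traced to the 19-membered macrocyclic ether A3, in which ring B carries a CH(SnBu3)–O–CH2 link to ring C. In the forward direction tin–lithium exchange with n-BuLi in the presence of a chiral bis(oxazoline) would give the alpha-alkoxy benzylic carbanion. The ring C benzyl group would then migrate from oxygen to carbon in a [1,2]-Wittig rearrangement, forming the carbon–carbon bond, the 18-membered ring and the stereocentre together.
- In its favour: one step creates a skeletal bond, the final ring size and the stereocentre, and the ring to be closed beforehand is an ordinary macrocyclic benzyl ether. In bond economy this is better than the chosen plan, which needs a separate reduction for the stereocentre. In the difficulty of the first ring closure it is at least equal.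
- Against it here: the rearrangement goes through a radical pair, and ligand control of such recombinations on a configurationally labile benzylic organolithium is usually modest. Competing [2,3]-shift onto ring C and deprotonation at the other benzylic position are plausible. The carbanion is destabilised by the para-aryloxy group. A stoichiometric organotin precursor is also needed.
- Comparison: the alternative builds carbon–carbon where the chosen plan builds carbon–oxygen, so it still needs a separate solution for the trioxygenated ring A and its ether to ring B. If the enantiomeric purity were insufficient, an oxidation and asymmetric reduction would have to follow, which removes the step advantage. The chosen plan sets the stereocentre with a catalyst class of known sense on aryl benzyl ketones.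

Alternative 3: The cut is the bond between the bridging oxygen and ring B, the other carbon–oxygen bond of the same ether that the chosen plan forms. The nitro-substituted macrocycle A6 is traced to the open-chain phenol A5, which has a free ring A hydroxyl, a 4-fluoro-3-nitrophenyl ring B and the (S)-carbinol already in place as a silyl ether. In the forward direction K2CO3 in dilute DMF would generate the ring A phenoxide, which displaces fluoride and closes the 18-membered ring.
- In its favour: nitro-activated macrocyclic substitution is one of the best-precedented closures of diaryl ether macrocycles. It is mild, needs no oxidant and tolerates the protected carbinol. In reliability of ring closure it is better than the chosen plan. Setting the stereocentre on an open-chain ketone is also an advantage.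
- Against it here: A6 still carries the nitro group, and its removal costs a reduction and a reductive deamination in the presence of benzyl ethers and an acid-sensitive benzylic silyl ether. A5 needs a ring A with one free and two protected oxygens in a defined order, which means a regioselective protection sequence on a pyrogallol-type ring.
- Comparison: both plans form the same ether oxygen bridge, from opposite sides. In the chosen plan the activating bromines are not waste, since one becomes the catechol hydroxyl. In the alternative the activating nitro group must be removed without trace. The alternative is expected to be two to four steps longer, but its ring closure is mechanistically more secure.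

Key step: step 8

## Route

Remark: the ring C hydroxyl is carried as a benzyl ether and not as an ester, because an aryl ester would be at risk in the basic olefination and would need extra steps to install; compounds 1, 2, 5 and 10 are taken as catalogue chemicals.

Step 1
Reactants: 1 4-tert-butoxystyrene; 2 3-bromophenol
Product: 4 3-[2-(4-tert-butoxyphenyl)ethyl]phenol, via B-alkyl-9-BBN adduct 3 (not isolated)
Conditions: 9-BBN (0.95 equiv to 1), THF, 0 °C → rt; then 2, PdCl2(dppf) (3 mol %), K3PO4 (3 M aq.), DMF, 60 °C
Reagents that add atoms: none
Why: Anti-Markovnikov hydroboration puts boron on the terminal carbon, and the B-alkyl Suzuki–Miyaura coupling then forms the ring D–CH2 bond directly at the bibenzyl oxidation level; the phenoxide and the tert-butyl ether are inert to the borane, the base and zerovalent palladium.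

Step 2
Reactants: 5 2-fluoro-3-hydroxybenzaldehyde
Product: 6 3-(benzyloxy)-2-fluorobenzaldehyde
Conditions: BnBr, K2CO3, DMF, rt
Reagents that add atoms: benzyl bromide, BrCc1ccccc1
Why: Williamson etherification of the phenoxide; at room temperature alkylation by benzyl bromide should be much faster than any self-condensation by fluoride displacement.

Step 3
Reactants: 4 3-[2-(4-tert-butoxyphenyl)ethyl]phenol; 6 3-(benzyloxy)-2-fluorobenzaldehyde
Product: 7 3-(benzyloxy)-2-{3-[2-(4-tert-butoxyphenyl)ethyl]phenoxy}benzaldehyde
Conditions: K2CO3, DMF, 110 °C
Reagents that add atoms: none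
Why: Nucleophilic aromatic substitution; the phenoxide adds to the fluorine-bearing carbon ortho to the formyl group, which stabilises the Meisenheimer intermediate, and 4 has only one free phenol so only one ether can form.

Step 4
Reactants: 7 3-(benzyloxy)-2-{3-[2-(4-tert-butoxyphenyl)ethyl]phenoxy}benzaldehyde
Product: 8 3-(benzyloxy)-2-{3-[2-(4-hydroxyphenyl)ethyl]phenoxy}benzaldehyde
Conditions: TFA/CH2Cl2 (1:4), 0 °C → rt
Reagents that add atoms: none
Why: Acidolysis of the aryl tert-butyl ether by loss of the tert-butyl cation as isobutene; the benzyl ether, the diaryl ether and the aldehyde should be stable to brief TFA treatment.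

Step 5
Reactants: 8 3-(benzyloxy)-2-{3-[2-(4-hydroxyphenyl)ethyl]phenoxy}benzaldehyde
Product: 9 3-(benzyloxy)-2-{3-[2-(3,5-dibromo-4-hydroxyphenyl)ethyl]phenoxy}benzaldehyde
Conditions: NBS (2.05 equiv), MeCN, 0 °C → rt, dark
Reagents that add atoms: N-bromosuccinimide, O=C1CCC(=O)N1Br
Why: Electrophilic aromatic bromination; the para-blocked free phenol takes both bromines at its ortho carbons, while ring C is deactivated by the formyl group and the aryl ethers of rings C and D are far less reactive than a phenol.

Step 6
Reactants: 10 4-tert-butoxybenzaldehyde
Product: 12 diphenyl [anilino(4-tert-butoxyphenyl)methyl]phosphonate (racemic), via N-aryl aldimine 11 (not isolated)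
Conditions: PhNH2, (PhO)2P(O)H, i-PrOH, rt
Reagents that add atoms: aniline, Nc1ccccc1; diphenyl phosphite, O=[PH](Oc1ccccc1)Oc1ccccc1
Why: Kabachnik–Fields three-component condensation (imine formation, then Pudovik addition of the phosphite); the new stereocentre is racemic and is destroyed in step 7.

Step 7
Reactants: 9 3-(benzyloxy)-2-{3-[2-(3,5-dibromo-4-hydroxyphenyl)ethyl]phenoxy}benzaldehyde; 12 diphenyl [anilino(4-tert-butoxyphenyl)methyl]phosphonate
Product: 15 1-(4-hydroxyphenyl)-2-(3-(benzyloxy)-2-{3-[2-(3,5-dibromo-4-hydroxyphenyl)ethyl]phenoxy}phenyl)ethan-1-one (seco bis-phenol ketone), via N-phenyl enamine 13 (not isolated), via tert-butyl ether ketone 14 (not isolated)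
Conditions: Cs2CO3 (3 equiv), THF/i-PrOH (4:1), rt; then 3 M HCl, rt; then TFA/CH2Cl2 (1:4), 0 °C → rt
Reagents that add atoms: water, O
Why: Horner–Wittig olefination of the alpha-amino phosphonate carbanion (an acyl anion equivalent) with the aldehyde gives the enamine, aqueous acid hydrolyses it to the benzyl aryl ketone, and TFA removes the tert-butyl group; the extra carbonate turns the acidic dibromophenol into a spectator phenoxide.

Step 8
Reactants: 15 seco bis-phenol ketone
Product: 17 macrocyclic bromophenol ketone (18-membered ring; ring A hydroxyl flanked by bromine and by the new ether oxygen to ring B; ring C benzyl ether), via bromodienone macrocycle 16 (not isolated)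
Conditions: glassy-carbon anode, Pt cathode, undivided cell, LiClO4 (0.1 M), MeOH, about +1.0 V vs SCE, 2.1 F/mol, 1 mM, rt; then Zn dust, AcOH, rt
Reagents that add atoms: none
Why: Anodic removal of two electrons and one proton from the acidic, most easily oxidised 2,6-dibromophenol of ring A gives a phenoxenium ion whose charge sits on the two bromine-bearing ortho carbons and on the para carbon. The ring B phenol oxygen adds to an ortho carbon and gives the 6-aryloxy-6-bromocyclohexa-2,4-dienone 16; zinc in acetic acid then reduces the carbon–bromine bond next to the carbonyl, bromide leaves and the ring rearomatises to 17. The closest known reaction type is the anodic (or Tl(NO3)3) oxidation of ortho,ortho-dihalophenols with zinc work-up, used to close isodityrosine-type diaryl ether macrocycles. The 18-membered ring closes by oxygen attack on a trigonal carbon of a delocalised cation, a macrocyclic etherification run at about 1 mM so that ring closure can outrun dimerisation. No stereocentre results: the sp3 carbon of 16 is racemic and becomes planar again on reduction. The step needs oxidation of ring A only, oxygen attack instead of carbon attack, and ortho attack instead of para attack. The ketone raises the oxidation potential of the ring B phenol and deactivates its ortho carbons, the ring C oxygen is an ether, the para carbon of ring A is blocked so that a methanol adduct there should be reduced back to 15 by zinc, and the two ortho carbons are equivalent so only one regioisomer can form. Because the benzylic carbon on ring B is a carbonyl, no para-quinone methide can arise there.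

Step 9
Reactants: 17 macrocyclic bromophenol ketone
Product: 18 ring A O-benzyl ether of 17 (macrocyclic bromo ketone with two benzyl ethers)
Conditions: BnBr, K2CO3, DMF, rt → 40 °C
Reagents that add atoms: benzyl bromide, BrCc1ccccc1
Why: Williamson etherification; carbonate deprotonates the bromophenol but is too weak to enolise the ketone to a useful extent, so alkylation should occur on oxygen only.

Step 10
Reactants: 18 macrocyclic bromo ketone bis(benzyl ether)
Product: 20 macrocyclic phenol ketone (ring A: OH, OBn, O–ring B on adjacent carbons; ring C: OBn), via pinacol boronate 19 (not isolated)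
Conditions: B2pin2, PdCl2(dppf) (5 mol %), KOAc, dioxane, 90 °C; filter; then H2O2 (30 % aq.), NaHCO3, THF/H2O, 0 °C → rt
Reagents that add atoms: bis(pinacolato)diboron, CC1(C)OB(OC1(C)C)B1OC(C)(C)C(C)(C)O1; hydrogen peroxide, OO
Why: Miyaura borylation (oxidative addition, acetate-assisted transmetallation, reductive elimination) followed by oxidation of the carbon–boron bond with 1,2-shift of the aryl group to oxygen; acetate and hydrogen carbonate are too weak to enolise the ketone, and the oxygen enters exactly where the bromine was.

Step 11
Reactants: 20 macrocyclic phenol ketone
Product: 21 (S)-configured macrocyclic benzylic alcohol (ring A: OH, OBn, O–ring B; ring C: OBn)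
Conditions: RuCl(p-cymene)[(S,S)-TsDPEN] (2 mol %), HCO2H/Et3N (5:2), DMF, 40 °C
Reagents that add atoms: none
Why: Noyori–Ikariya asymmetric transfer hydrogenation; hydride on ruthenium and the proton on nitrogen are delivered in an outer-sphere six-membered transition state in which ring B lies against the p-cymene ligand (CH/π attraction), which with the (S,S) ligand should give the (S)-carbinol as it does for aryl alkyl ketones, and loss of CO2 makes the reduction irreversible.

Step 12
Reactants: 21 (S)-configured macrocyclic benzylic alcohol
Product: 22 target, (S)-configured macrocyclic tetrol CNP0356934.1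
Conditions: H2 (1 atm), Pd/C (10 %), EtOAc/EtOH, rt
Reagents that add atoms: none
Why: Hydrogenolysis of the two benzyl aryl ethers on palladium under neutral conditions; without acid the secondary benzylic carbon–oxygen bond should be cleaved much more slowly than the benzyl ethers, and the stereocentre is not involved.

## Compound list

1 | 4-tert-butoxystyrene | CC(C)(C)Oc1ccc(C=C)cc1 | starting material
2 | 3-bromophenol | Oc1cccc(Br)c1 | starting material
3 | B-[2-(4-tert-butoxyphenyl)ethyl]-9-borabicyclo[3.3.1]nonane (not isolated) | CC(C)(C)Oc1ccc(CCB2C3CCCC2CCC3)cc1 | intermediate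
4 | 3-[2-(4-tert-butoxyphenyl)ethyl]phenol | CC(C)(C)Oc1ccc(CCc2cccc(O)c2)cc1 | intermediate
5 | 2-fluoro-3-hydroxybenzaldehyde | O=Cc1cccc(O)c1F | starting material
6 | 3-(benzyloxy)-2-fluorobenzaldehyde | O=Cc1cccc(OCc2ccccc2)c1F | intermediate
7 | 3-(benzyloxy)-2-{3-[2-(4-tert-butoxyphenyl)ethyl]phenoxy}benzaldehyde | O=Cc1cccc(OCc2ccccc2)c1Oc1cccc(CCc2ccc(OC(C)(C)C)cc2)c1 | intermediate
8 | 3-(benzyloxy)-2-{3-[2-(4-hydroxyphenyl)ethyl]phenoxy}benzaldehyde | O=Cc1cccc(OCc2ccccc2)c1Oc1cccc(CCc2ccc(O)cc2)c1 | intermediate
9 | 3-(benzyloxy)-2-{3-[2-(3,5-dibromo-4-hydroxyphenyl)ethyl]phenoxy}benzaldehyde | O=Cc1cccc(OCc2ccccc2)c1Oc1cccc(CCc2cc(Br)c(O)c(Br)c2)c1 | intermediate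
10 | 4-tert-butoxybenzaldehyde | CC(C)(C)Oc1ccc(C=O)cc1 | starting material
11 | (E)-N-(4-tert-butoxybenzylidene)aniline (not isolated) | CC(C)(C)Oc1ccc(/C=N/c2ccccc2)cc1 | intermediate
12 | diphenyl [anilino(4-tert-butoxyphenyl)methyl]phosphonate, racemic | CC(C)(C)Oc1ccc(cc1)C(Nc1ccccc1)P(=O)(Oc1ccccc1)Oc1ccccc1 | intermediate
13 | N-[1-(4-tert-butoxyphenyl)-2-(3-(benzyloxy)-2-{3-[2-(3,5-dibromo-4-hydroxyphenyl)ethyl]phenoxy}phenyl)ethenyl]aniline, double-bond geometry not defined (not isolated) | CC(C)(C)Oc1ccc(cc1)C(Nc1ccccc1)=Cc1cccc(OCc2ccccc2)c1Oc1cccc(CCc2cc(Br)c(O)c(Br)c2)c1 | intermediate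
14 | 1-(4-tert-butoxyphenyl)-2-(3-(benzyloxy)-2-{3-[2-(3,5-dibromo-4-hydroxyphenyl)ethyl]phenoxy}phenyl)ethan-1-one (not isolated) | CC(C)(C)Oc1ccc(cc1)C(=O)Cc1cccc(OCc2ccccc2)c1Oc1cccc(CCc2cc(Br)c(O)c(Br)c2)c1 | intermediate
15 | 1-(4-hydroxyphenyl)-2-(3-(benzyloxy)-2-{3-[2-(3,5-dibromo-4-hydroxyphenyl)ethyl]phenoxy}phenyl)ethan-1-one, seco bis-phenol ketone | Oc1ccc(cc1)C(=O)Cc1cccc(OCc2ccccc2)c1Oc1cccc(CCc2cc(Br)c(O)c(Br)c2)c1 | intermediate
16 | bromodienone macrocycle: ring A as 6-aryloxy-2,6-dibromocyclohexa-2,4-dienone, racemic at the sp3 carbon (not isolated) | O=C1C(Br)=CC2=CC1(Br)Oc1ccc(cc1)C(=O)Cc1cccc(OCc3ccccc3)c1Oc1cccc(c1)CC2 | intermediate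
17 | macrocyclic bromophenol ketone, ring C benzyl ether | Brc1cc2cc(c1O)Oc1ccc(cc1)C(=O)Cc1cccc(OCc3ccccc3)c1Oc1cccc(c1)CC2 | intermediate
18 | macrocyclic bromo ketone, ring A and ring C benzyl ethers | Brc1cc2cc(c1OCc4ccccc4)Oc1ccc(cc1)C(=O)Cc1cccc(OCc3ccccc3)c1Oc1cccc(c1)CC2 | intermediate
19 | macrocyclic pinacol boronate ketone, two benzyl ethers (not isolated) | CC1(C)OB(OC1(C)C)c1cc2cc(c1OCc4ccccc4)Oc1ccc(cc1)C(=O)Cc1cccc(OCc3ccccc3)c1Oc1cccc(c1)CC2 | intermediate
20 | macrocyclic phenol ketone, two benzyl ethers | Oc1cc2cc(c1OCc4ccccc4)Oc1ccc(cc1)C(=O)Cc1cccc(OCc3ccccc3)c1Oc1cccc(c1)CC2 | intermediate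
21 | (S)-macrocyclic benzylic alcohol, two benzyl ethers | Oc1cc2cc(c1OCc4ccccc4)Oc1ccc(cc1)[C@@H](O)Cc1cccc(OCc3ccccc3)c1Oc1cccc(c1)CC2 | intermediate
22 | CNP0356934.1, (S)-configured macrocyclic bis(bibenzyl) tetrol | Oc1cc2cc(c1O)Oc1ccc(cc1)[C@@H](O)Cc1cccc(O)c1Oc1cccc(c1)CC2 | target

## Step count and least certain steps

Total: 12 steps. Longest linear sequence: 10 steps (1, 3, 4, 5, 7, 8, 9, 10, 11, 12); steps 2 and 6 are side branches.

**Step 8 (key step).** The phenoxenium ion may be captured by methanol, or by a second molecule, faster than the 18-membered ring can close, because the acyl-substituted ring B phenol is a weak nucleophile and the closure is entropically costly.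
- Fallback, from 9 back to 18: the same bond is made with reversed roles, the ring A bromide acting as electrophile in a copper-catalysed Ullmann etherification.
- 9 is benzylated (BnBr, K2CO3, DMF) to the dibromo bis(benzyl ether) aldehyde F1.
- Olefination of F1 with 12 as in step 7 gives the N-phenyl enamine F2, aqueous HCl the tert-butyl ether ketone F3, and TFA the ring B phenol F4.
- F4 is cyclised with CuI, N,N-dimethylglycine and Cs2CO3 in dioxane at 100 °C under high dilution.
- The two bromines of F4 are equivalent, so substitution of either gives 18, and step 9 is then not needed.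

**Step 7.** Addition of the phosphonate carbanion to the hindered ortho-aryloxy aldehyde may be slow or incomplete in the presence of the caesium phenoxide, and the reagent may be consumed by the base.
- Fallback, from 9 back to 14 (the last intermediate of step 7): the same carbon–carbon bond is made by alkylation of an acyl anion equivalent.
- NaBH4 in MeOH reduces 9 to the benzylic alcohol F5, and PBr3 in CH2Cl2 at 0 °C gives the benzylic bromide F6.
- Compound 10 with propane-1,3-dithiol and catalytic iodine gives the dithiane F7.
- F7 is lithiated with n-BuLi in THF, and 2.2 equivalents of the anion (one is spent on the phenol) are treated with F6 at −78 °C to give the alkylated dithiane F8.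
- Hg(ClO4)2 and CaCO3 in aqueous THF unmask the ketone 14, which TFA converts to 15 as in step 7.

**Step 10.** Oxidative addition at the electron-rich bromide next to the benzyloxy group may be slow, so that reductive loss of bromine competes with borylation.
- Fallback, from 18 back to 21: the order is changed so that the oxygen is introduced by direct copper-catalysed hydroxylation once the ketone is gone.
- Transfer hydrogenation of 18 under the conditions of step 11 gives the (S)-bromo alcohol F9.
- Cu(acac)2 with N,N'-bis(4-hydroxy-2,6-dimethylphenyl)oxalamide and LiOH in DMSO/H2O at 80 °C replaces the bromine of F9 by hydroxyl and gives 21.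

**Step 11.** Face selectivity or rate may be poor, because the ketone is held in a cyclophane and ring B may not be able to dock against the arene ligand of the catalyst.
- Fallback, from 20 back to 21: a borane reduction steered by an oxazaborolidine, in which the ketone oxygen is bound to boron inside the reagent and no contact with a metal-bound arene is needed.
- 20 is treated with (R)-2-methyl-CBS-oxazaborolidine and BH3·SMe2 (one extra equivalent for the phenol) in THF at −20 °C.
- This should give the (S)-alcohol 21 directly; no new compound arises.

**Step 12.** Hydrogenolysis may go too far, with loss of the benzylic hydroxyl, which is activated by the para-aryloxy group.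
- Fallback, from 20 back to 22: the benzyl groups are removed before the carbinol exists.
- Hydrogenolysis of 20 (H2, Pd/C, EtOAc) gives the triphenol ketone F10, and Ac2O in pyridine gives the triacetate ketone F11.
- Transfer hydrogenation as in step 11 gives the (S)-triacetate alcohol F12.
- K2CO3 in degassed MeOH at 0 °C, quenched with aqueous NH4Cl, gives 22.

## Further compounds

F1 | step 8 | 3-(benzyloxy)-2-{3-[2-(4-benzyloxy-3,5-dibromophenyl)ethyl]phenoxy}benzaldehyde | O=Cc1cccc(OCc2ccccc2)c1Oc1cccc(CCc2cc(Br)c(OCc3ccccc3)c(Br)c2)c1
F2 | step 8 | N-[1-(4-tert-butoxyphenyl)-2-(3-(benzyloxy)-2-{3-[2-(4-benzyloxy-3,5-dibromophenyl)ethyl]phenoxy}phenyl)ethenyl]aniline, double-bond geometry not defined | CC(C)(C)Oc1ccc(cc1)C(Nc1ccccc1)=Cc1cccc(OCc2ccccc2)c1Oc1cccc(CCc2cc(Br)c(OCc3ccccc3)c(Br)c2)c1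
F3 | step 8 | 1-(4-tert-butoxyphenyl)-2-(3-(benzyloxy)-2-{3-[2-(4-benzyloxy-3,5-dibromophenyl)ethyl]phenoxy}phenyl)ethan-1-one | CC(C)(C)Oc1ccc(cc1)C(=O)Cc1cccc(OCc2ccccc2)c1Oc1cccc(CCc2cc(Br)c(OCc3ccccc3)c(Br)c2)c1
F4 | step 8 | 1-(4-hydroxyphenyl)-2-(3-(benzyloxy)-2-{3-[2-(4-benzyloxy-3,5-dibromophenyl)ethyl]phenoxy}phenyl)ethan-1-one | Oc1ccc(cc1)C(=O)Cc1cccc(OCc2ccccc2)c1Oc1cccc(CCc2cc(Br)c(OCc3ccccc3)c(Br)c2)c1
F5 | step 7 | 2,6-dibromo-4-[2-(3-{2-(benzyloxy)-6-(hydroxymethyl)phenoxy}phenyl)ethyl]phenol | OCc1cccc(OCc2ccccc2)c1Oc1cccc(CCc2cc(Br)c(O)c(Br)c2)c1
F6 | step 7 | 2,6-dibromo-4-[2-(3-{2-(benzyloxy)-6-(bromomethyl)phenoxy}phenyl)ethyl]phenol | BrCc1cccc(OCc2ccccc2)c1Oc1cccc(CCc2cc(Br)c(O)c(Br)c2)c1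
F7 | step 7 | 2-(4-tert-butoxyphenyl)-1,3-dithiane | CC(C)(C)Oc1ccc(cc1)C1SCCCS1
F8 | step 7 | 2-(4-tert-butoxyphenyl)-2-(3-(benzyloxy)-2-{3-[2-(3,5-dibromo-4-hydroxyphenyl)ethyl]phenoxy}benzyl)-1,3-dithiane | CC(C)(C)Oc1ccc(cc1)C1(Cc2cccc(OCc3ccccc3)c2Oc2cccc(CCc3cc(Br)c(O)c(Br)c3)c2)SCCCS1
F9 | step 10 | (S)-macrocyclic bromo alcohol, ring A and ring C benzyl ethers | Brc1cc2cc(c1OCc4ccccc4)Oc1ccc(cc1)[C@@H](O)Cc1cccc(OCc3ccccc3)c1Oc1cccc(c1)CC2
F0 | step 11 | none | none
F10 | step 12 | macrocyclic triphenol ketone | Oc1cc2cc(c1O)Oc1ccc(cc1)C(=O)Cc1cccc(O)c1Oc1cccc(c1)CC2
F11 | step 12 | macrocyclic triacetate ketone | CC(=O)Oc1cc2cc(c1OC(C)=O)Oc1ccc(cc1)C(=O)Cc1cccc(OC(C)=O)c1Oc1cccc(c1)CC2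
F12 | step 12 | (S)-macrocyclic triacetate alcohol | CC(=O)Oc1cc2cc(c1OC(C)=O)Oc1ccc(cc1)[C@@H](O)Cc1cccc(OC(C)=O)c1Oc1cccc(c1)CC2
A1 | alternative 1 | 19-membered macrolactone: ring D carboxylate esterified by the ring C phenol, (S)-silyl ether, three benzyl ethers | C(c1ccccc1)Oc1cc2cc(c1OCc1ccccc1)Oc1ccc(cc1)[C@@H](O[Si](C)(C)C(C)(C)C)Cc1cccc(OCc3ccccc3)c1OC(=O)c1cccc(c1)CC2
A2 | alternative 1 | fully protected target macrocycle (three benzyl ethers, one TBS ether) | C(c1ccccc1)Oc1cc2cc(c1OCc1ccccc1)Oc1ccc(cc1)[C@@H](O[Si](C)(C)C(C)(C)C)Cc1cccc(OCc3ccccc3)c1Oc1cccc(c1)CC2
A3 | alternative 2 | 19-membered macrocyclic alpha-stannyl dibenzyl ether, three aryl TBS ethers, racemic at the stannylated carbon | CC(C)(C)[Si](C)(C)Oc1cc2cc(c1O[Si](C)(C)C(C)(C)C)Oc1ccc(cc1)C(OCc1cccc(O[Si](C)(C)C(C)(C)C)c1Oc1cccc(c1)CC2)[Sn](CCCC)(CCCC)CCCC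
A4 | alternative 2 | tris-silyl ether of the target | CC(C)(C)[Si](C)(C)Oc1cc2cc(c1O[Si](C)(C)C(C)(C)C)Oc1ccc(cc1)[C@@H](O)Cc1cccc(O[Si](C)(C)C(C)(C)C)c1Oc1cccc(c1)CC2
A5 | alternative 3 | open-chain (S)-silyl ether with free ring A phenol and 4-fluoro-3-nitrophenyl ring B | Oc1cc(CCc2cccc(Oc3c(OCc4ccccc4)cccc3C[C@H](O[Si](C)(C)C(C)(C)C)c3ccc(F)c(c3)[N+](=O)[O-])c2)cc(OCc2ccccc2)c1OCc1ccccc1
A6 | alternative 3 | nitro-substituted protected macrocycle | C(c1ccccc1)Oc1cc2cc(c1OCc1ccccc1)Oc1ccc(cc1[N+](=O)[O-])[C@@H](O[Si](C)(C)C(C)(C)C)Cc1cccc(OCc3ccccc3)c1Oc1cccc(c1)CC2
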